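**Don't stop.** Leave the larch flask stirring; it is the flask asked about.

- larch: substrate 0.018 M; reagent in the second phase 0.0171 M; the very flask that is asked about, followed so far
- flask: substrate 0.018 M; reagent in the second phase 0.0171 M; time 12 h; volume of the second phase over the first 2.0

larch run (percent of the substrate charged)

| time / h | target / % | substrate / % |
|---|---|---|
| 1.00 | 19.3 | 78.6 |
| 1.50 | 26.5 | 69.1 |
| 2.50 | 35.4 | 54.1 |
| 4.00 | 39.4 | 38.7 |

(standard deviation of a reading: 0.3 percentage points)

- in the second phase: reagent in the second phase; everything else is in the first
- charges count per volume of the first phase; a concentration in a rate is the amount of a species over the volume of its own phase; every rate counts per litre of the first phase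
- the earlier runs hold the two phases in the same ratio of volumes as the flask asked about

1. the best time, 12 h at the latest, for target
2. the amount of target, in percent of the substrate charged, at that time
3. earliest time at which at least nineteen twentieths of that best amount are there
4. latest time at which they still are

**Now.** At 4.00 h the flask holds 38.7 % of the charge as substrate and 39.4 % as target. The remainder I count as target lost.

**My reckoning.** Take each end alone, using the last two readings. Substrate falls at 0.223 h⁻¹, a pseudo-first-order rate. The lost fraction grows, per unit of mean target, at 0.203 h⁻¹. Now join them: target stands still where making equals loss. So take the hold ratio 1.10, the target-to-substrate ratio at the peak. Below it target rises; above it target falls. Both rates are readings and carry their scatter.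

The last reading gives 1.02, less than the hold ratio. So target is still rising there, slowly. My reckoning gives a direction, not a time.

**When you come.** The forecast gives the times: a peak of 39.5 % at 4.1 h, with the margin held from 3.05 h to 5.6 h, on the ground that “Formation equals loss” near that peak. Don't let the flask run past the end of that margin.

**The result.** The flask peaks at 39.5 % at 4.18 h and holds the margin from 2.98 h to 5.71 h, so from the last reading at 4.00 h you have 1.71 h to work up.

    reagent in the reaction phase → decomposed reagent (k = 0.200 h⁻¹)
    target ⇌ isomer of the product (K = 14.4, k = 0.202 h⁻¹)
    reagent in the reaction phase ⇌ reagent in the second phase, rate k3*([reagent in the reaction phase] - [reagent in the second phase]/K3) per volume of the first phase (partition coefficient = 0.770, kL = 0.480 h⁻¹)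
    substrate + reagent in the reaction phase → target (k = 562 M⁻¹ h⁻¹)

**Next reading.** At 4.18 h the flask holds 37.4 % substrate and 39.5 % target, a ratio of 1.06, close to the hold ratio 1.10. The neighbouring flask has the same charges and is read at 5.0 h. It holds 31.8 % substrate and 38.9 % target, a ratio of 1.22, higher than the hold ratio. Its target stands below the 39.5 % reached earlier.

The data stem from a simulated flask with constants of no real substance, and the scatter is random.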